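## Structural features

The target is a 2,2-disubstituted chroman: an orcinol-type benzene ring A (methyl on C5, free hydroxyl on C7) is fused through C4a–C8a to the dihydropyran ring B (O1, C2, C3, C4). C2 is the only stereocentre. It is a fully substituted, oxygen-bearing carbon of R configuration that carries O1, a methyl group, C3 and a nine-carbon chain, so no neighbouring stereocentre is available to relay its configuration. The chain (C1' to C8' outward from C2) holds an E-trisubstituted alkene at C3'=C4' and ends in a Z-configured α-methyl enoate at C7'=C8' (methyl ester), the less stable geometry. The fragile groups are: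
- the Z-enoate, which can isomerise to E through reversible conjugate addition, strong base or radicals, and whose ester can be saponified;
- the tertiary alkyl aryl ether C2–O1, which would ionise and racemise in strong acid;
- the electron-rich ring A;
- the isolated trisubstituted alkene, which can enter cation cyclisations.

The real difficulty is the quaternary C2, whose two carbon arms differ only three bonds away, together with the geometry of two trisubstituted alkenes. The key step exploits the fact that C2 with O1, its methyl, C3–C4 and C1' to C5' (plus the methyl on C4') is the whole skeleton of a linalool. The carbinol carbon is C2, the vinyl group is C3–C4, and the homoprenyl group is C1'–C4' with its E-methyl as C5'. Once the chain has been lengthened at C5' and ring A hung on C4, only the aryl ether bond O1–C8a of ring B is missing, and forming it does not touch C2.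

## Logic of the disconnections

15 to 14: the O–CH2 bond of a methoxymethyl acetal on the C7 oxygen is cut (a functional-group change, no skeletal bond). The C7 oxygen has to be masked because a free phenoxide would compete as an oxygen nucleophile in both palladium steps. The gain is only enabling. The demand on the forward step is an unmasking that spares the Z-enoate, the C2–O1 ether and the C3'=C4' alkene, which points to catalytic acid in methanol, where ester exchange is degenerate.

14 to 13: O1–C8a is cut. This opens ring B and turns the cyclic quaternary ether into an acyclic tertiary carbinol whose configuration is already that of the target. The forward step must arylate a hindered tertiary hydroxyl with an ortho bromide under a base weak enough for the methyl ester and the Z geometry, and it must leave the C2–O bond intact. The bromide is kept in 13 rather than a second iodide so that the two halogens can be told apart one step earlier. The acetal is kept because it withstands carbonate and phosphate bases at elevated temperature.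

13 to 8 and 11 (through 12): C4–C4a is cut. This divides the molecule into a sixteen-carbon chain piece and a nine-carbon arene, and the terminal vinyl group of 8 becomes the latent C3–C4 unit. The forward step demands hydroboration of the monosubstituted alkene only, and cross-coupling at the iodide of 11, which sits between bromine and methyl, while the bromide survives.

11 to 10 to 9: the acetal O–CH2 bond and the aryl C–I bond are cut, leading back to a commercial bromocresol. The demand is iodination para to the hydroxyl, at the position flanked by bromine and methyl.

8 to 6 and 7: C7'=C8' is cut. The Z-enoate is the least stable element of the chain and is best made kinetically, as late as the chain allows, from an aldehyde and a commercial phosphonate. The forward step needs high Z selectivity in the presence of a free tertiary hydroxyl.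

6 to 4 (through 5) to 3: the aldehyde is traced to a nitrile and C5'–C6' is cut, so the two carbons C6' and C7' arrive as a cyanomethyl anion. A nitrile is chosen over an ester as the aldehyde precursor because hydride addition stops at the imine stage. The forward alkylation must go by direct displacement at the primary allylic carbon and must tolerate the hydroxyl.

3 to 2 to 1: the C5'–Br and C5'–O bonds are cut, which returns all ten carbons and the stereocentre to 1. The forward steps need oxidation of the E-methyl group only, with E geometry, and activation of the primary allylic hydroxyl in the presence of the tertiary one.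

## Other disconnections considered

Alternative 1: The cut is C3=C4, made as an alkene, with C2 created by desymmetrisation. The prochiral triene 2-ethenyl-5-(methoxymethoxy)-1-methyl-3-[(3-methylpenta-1,4-dien-3-yl)oxy]benzene A1 would be closed by asymmetric ring-closing metathesis with a chiral molybdenum imido alkylidene biphenolate of the type Mo(NAr)(CHCMe2Ph)(biphenolate). The aryl vinyl group and one of the two enantiotopic carbinol vinyl groups join through a molybdacyclobutane, ethylene is lost, and (R)-2-ethenyl-7-(methoxymethoxy)-2,5-dimethyl-2H-chromene A2 results. The remaining vinyl group would then be hydroborated and coupled with methyl (2Z,6E)-7-iodo-2,6-dimethylhepta-2,6-dienoate A3 to install the chain in one convergent step.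
- In its favour: ring B and the stereocentre form together, control is catalytic and either enantiomer is accessible, and the aryl C–O bond is made early on a simple substrate.
- Against it here: A1 is the aryl ether of a tertiary bis-allylic alcohol, which is hard to make (ionising conditions would give the linear dienyl ether, and arylating that alcohol is itself a difficult C–O coupling). The catalyst must also distinguish two vinyl groups on a carbon whose other substituents are methyl and aryloxy. The C3=C4 bond of ring B must later be saturated in the presence of two trisubstituted alkenes. The alkylidene is air- and moisture-sensitive.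
- Comparison: on structure this plan creates C2 where the chosen plan buys it. On mechanism it relies on catalyst-controlled enantiotopic group selection, whereas the chosen plan needs no stereocontrol at all. On step economy it is longer, because A1 and A3 each need several steps and an extra reduction is added. It is the better plan on convergence of the chain and on independence from the enantiomeric purity of a natural starting material.

Alternative 2: The cuts are C8–C8a and C4a–C5 of ring A. The terminal carbanion of the dianion of pentane-2,4-dione A5 would acylate (S)-6-methyl-6-(4-methylpent-3-en-1-yl)oxan-2-one A4. The triketone, held as the hemiketal or enol ether of ring B, would then close by aldol reaction and lose two molecules of water to give (R)-2,5-dimethyl-2-(4-methylpent-3-en-1-yl)chroman-7-ol A6.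
- In its favour: ring A is built with the correct methyl and hydroxyl pattern from a trivial diketone, with no halogen, no palladium and no protecting group in the key step. The stereocentre is carried in unchanged; on this point it equals the chosen plan.
- Against it here: A4 is not a commercial enantiopure compound and needs its own synthesis. Acylation of a lactone by a dianion competes with enolisation and double addition. The polyketone can close through oxygen to a pyranone instead of through carbon, and the required aldol starts from the least acidic position, C4a. A6 still lacks C6' to C8' and the ester, so the whole chain extension (allylic oxidation, homologation, olefination) would follow on an electron-rich chromanol that needs protection.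
- Comparison: on structure it is the most economical way to make ring A and is the better plan in atom economy and in avoiding precious metals. On mechanism it rests on several equilibria that must all go one way. On step economy it is clearly longer and fully linear.

Alternative 3: The cut is O1–C2, with the stereocentre set by a chiral ligand. Racemic methyl [5-[2-hydroxy-4-(methoxymethoxy)-6-methylphenyl]-3-methylpent-1-en-3-yl] carbonate A7 would be ionised by Pd2(dba)3 with a chiral diphosphine. Both enantiomers converge on interconverting allyl complexes, and the phenol oxygen attacks the substituted terminus to give (S)-2-ethenyl-7-(methoxymethoxy)-2,5-dimethylchromane A8. This has the same spatial arrangement as the target; the descriptor is S only because the vinyl group outranks C3. The chain would again come from hydroboration and coupling with A3.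
- In its favour: the asymmetric allylic etherification of phenols to 2-vinylchromans is a developed reaction class, the racemate is used in full, no extra unsaturation is left in ring B (better than Alternative 1), and the chain is attached convergently.
- Against it here: enantiomeric purity depends on allyl equilibration being faster than ring closure and must be established. The tertiary allylic carbonate is prone to elimination. A7 needs a regioselectively alkylated and mono-protected orcinol, and A3 must also be made.
- Comparison: on structure it breaks and remakes the bond at the stereocentre, which the chosen plan never touches. On mechanism it is ligand-controlled, where the chosen plan is stereochemically passive. On step economy it is about equal in longest linear sequence and somewhat longer in total. It is the better plan on flexibility and on freedom from the enantiomeric purity of commercial linalool, and its ring-closing step is milder than a tertiary-alkoxide arylation.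

Key step: step 9

Assumption: commercial (R)-(−)-linalool of high enantiomeric purity is used; since no bond to the carbinol carbon is broken, the enantiomeric purity of 15 equals that of 1.
Remark on descriptors: the carbinol carbon keeps one spatial arrangement from 1 to 15 and is R throughout, except in 12, where boron lowers the CIP rank of the C11–C12 arm and the descriptor reads S without any change at the centre.

## Route

Step 1
Reactants: 1 (R)-(−)-linalool, (3R)-3,7-dimethylocta-1,6-dien-3-ol
Product: 2 (2E,6R)-2,6-dimethylocta-2,7-diene-1,6-diol
Conditions: SeO2 (cat.), tBuOOH, salicylic acid (cat.), CH2Cl2, 0 °C to rt, stopped before over-oxidation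
Reagents that add atoms: tert-butyl hydroperoxide, CC(C)(C)OO (terminal oxidant; its oxygen is passed on through selenium dioxide, O=[Se]=O)
Why: Allylic oxidation by SeO2 (ene reaction followed by a [2,3]-sigmatropic shift) attacks the E-methyl group of the trisubstituted alkene and returns the E-allylic alcohol; the vinyl group has no allylic hydrogen and the stereocentre is not involved. Catalytic selenium with tBuOOH keeps the medium nearly neutral, so the tertiary allylic alcohol should not rearrange.

Step 2
Reactants: 2 (2E,6R)-2,6-dimethylocta-2,7-diene-1,6-diol
Product: 3 (3R,6E)-8-bromo-3,7-dimethylocta-1,6-dien-3-ol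
Conditions: CBr4 (1.1 equiv), PPh3 (1.15 equiv), CH2Cl2, −20 to 0 °C; used at once
Reagents that add atoms: carbon tetrabromide, BrC(Br)(Br)Br
Why: Appel reaction; the primary allylic hydroxyl forms the alkoxyphosphonium salt and is displaced by bromide far faster than the hindered tertiary hydroxyl, and limiting reagent at low temperature avoids allylic transposition. The E geometry and the stereocentre are untouched.

Step 3
Reactants: 3 (3R,6E)-8-bromo-3,7-dimethylocta-1,6-dien-3-ol
Product: 4 (4E,8R)-8-hydroxy-4,8-dimethyldeca-4,9-dienenitrile
Conditions: MeCN (5 equiv), nBuLi (4.5 equiv), THF, −78 °C; then 3 added slowly, −78 to −40 °C; aq. NH4Cl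
Reagents that add atoms: acetonitrile, CC#N
Why: Direct displacement of the primary allylic bromide by lithioacetonitrile (nitrile anion alkylation); the excess nucleophile absorbs the hydroxyl proton and suppresses double alkylation. At −78 °C the aggregated lithium tertiary alkoxide should be too poor a nucleophile to close a cyclic ether.

Step 4
Reactants: 4 (4E,8R)-8-hydroxy-4,8-dimethyldeca-4,9-dienenitrile
Product: 6 (4E,8R)-8-hydroxy-4,8-dimethyldeca-4,9-dienal, via N,O-bis(diisobutylalumanyl) aldimine 5 (not isolated)
Conditions: iBu2AlH (2.5 equiv), CH2Cl2, −78 to −40 °C; then aq. potassium sodium tartrate, then pH 5 acetate buffer, 0 °C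
Reagents that add atoms: water, O
Why: iBu2AlH adds once to a nitrile to give an N-aluminated aldimine that cannot be reduced further and is hydrolysed to the aldehyde on buffered work-up (nitrile to aldehyde reduction). One further equivalent is consumed by the hydroxyl, and the mildly acidic work-up should spare the tertiary allylic alcohol.

Step 5
Reactants: 6 (4E,8R)-8-hydroxy-4,8-dimethyldeca-4,9-dienal; 7 methyl 2-[bis(2,2,2-trifluoroethoxy)phosphoryl]propanoate
Product: 8 methyl (2Z,6E,10R)-10-hydroxy-2,6,10-trimethyldodeca-2,6,11-trienoate
Conditions: 7 (1.3 equiv), KN(SiMe3)2 (1.25 equiv), 18-crown-6, THF, −78 °C; then 6, −78 °C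
Reagents that add atoms: none
Why: Still–Gennari olefination; with the electron-poor bis(trifluoroethyl) phosphonate and a dissociated potassium counter-ion the oxaphosphetane collapses faster than it equilibrates, so the Z-trisubstituted enoate forms under kinetic control. The phosphonate anion is too weak a base to deprotonate the tertiary alcohol.

Step 6
Reactants: 9 3-bromo-5-methylphenol
Product: 10 3-bromo-4-iodo-5-methylphenol
Conditions: N-iodosuccinimide (1.05 equiv), TsOH·H2O (cat.), MeCN, 0 °C to rt, dark
Reagents that add atoms: N-iodosuccinimide, O=C1CCC(=O)N1I
Why: Electrophilic aromatic iodination; the hydroxyl directs the acid-activated iodinating agent to the para position, which is also ortho to the methyl group, as is usual for 3,5-disubstituted phenols.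

Step 7
Reactants: 10 3-bromo-4-iodo-5-methylphenol
Product: 11 1-bromo-2-iodo-5-(methoxymethoxy)-3-methylbenzene
Conditions: MOMCl (1.3 equiv), iPr2NEt (1.5 equiv), CH2Cl2, 0 °C to rt
Reagents that add atoms: chloromethyl methyl ether, COCCl
Why: O-alkylation of the phenol by the oxocarbenium-type electrophile (methoxymethyl ether formation). The acetal withstands the basic palladium steps and falls to mild acid at the end.

Step 8
Reactants: 8 methyl (2Z,6E,10R)-10-hydroxy-2,6,10-trimethyldodeca-2,6,11-trienoate; 11 1-bromo-2-iodo-5-(methoxymethoxy)-3-methylbenzene
Product: 13 methyl (2Z,6E,10R)-12-[2-bromo-4-(methoxymethoxy)-6-methylphenyl]-10-hydroxy-2,6,10-trimethyldodeca-2,6-dienoate, via B-alkyl-9-BBN borane 12 (not isolated)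
Conditions: 9-BBN (1.5 equiv), THF, 0 °C to rt; then aq. K3PO4 (3 equiv), 11 (1.2 equiv), PdCl2(dppf)·CH2Cl2 (5 mol %), AsPh3 (10 mol %), DMF, rt to 45 °C
Reagents that add atoms: none
Why: 9-BBN hydroborates the monosubstituted vinyl group at its terminal carbon much faster than the trisubstituted alkene or the enoate. The B-alkyl Suzuki–Miyaura coupling then occurs at the C–I bond, which undergoes oxidative addition well before C–Br with the dppf-ligated catalyst at mild temperature. The stereocentre is a spectator.

Step 9
Reactants: 13 methyl (2Z,6E,10R)-12-[2-bromo-4-(methoxymethoxy)-6-methylphenyl]-10-hydroxy-2,6,10-trimethyldodeca-2,6-dienoate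
Product: 14 methyl (2Z,6E)-9-[(2R)-7-(methoxymethoxy)-2,5-dimethylchroman-2-yl]-2,6-dimethylnona-2,6-dienoate
Conditions: Pd(OAc)2 (5 mol %), racemic 2-(di-tert-butylphosphino)-1,1'-binaphthyl (6 mol %), Cs2CO3 (1.5 equiv), toluene, 80 °C
Reagents that add atoms: none
Why: Pd(OAc)2 is reduced in the flask by the phosphine to a monoligated zerovalent palladium species that inserts into the C8a–Br bond of 13; Cs2CO3 then removes the proton of the coordinated tertiary hydroxyl and bromide is exchanged for alkoxide, giving a seven-membered aryl alkoxide complex of divalent palladium. Reductive elimination from this palladacycle forms O1–C8a and returns zerovalent palladium, and the bulk of the di-tert-butyl biaryl phosphine presses the aryl and alkoxide ligands together and so speeds this otherwise slow step. The closest known reaction type is the Buchwald–Hartwig-type intramolecular etherification of aryl bromides with tertiary alcohols to 2,2-disubstituted chromans. Ring B closes as a six-membered ring through aryl C–O bond formation, the new bond lying inside the ring and the closure passing through the seven-membered palladacycle. No stereocentre is formed, so the racemic ligand suffices, and C2 keeps the R configuration bought with 1 because the C2–O bond is never broken and no cation or radical develops at C2. The step needs C–O coupling to win over β-hydride elimination, alkene insertion and ester cleavage: the tertiary alkoxide has no hydrogen on its carbinol carbon, the two trisubstituted alkenes could insert only through medium-ring transition states, and a sparingly soluble carbonate in toluene leaves the methyl ester and the Z geometry alone. The acetal on the C7 oxygen keeps that oxygen from competing as a nucleophile.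

Step 10
Reactants: 14 methyl (2Z,6E)-9-[(2R)-7-(methoxymethoxy)-2,5-dimethylchroman-2-yl]-2,6-dimethylnona-2,6-dienoate
Product: 15 methyl (2Z,6E)-9-[(2R)-7-hydroxy-2,5-dimethylchroman-2-yl]-2,6-dimethylnona-2,6-dienoate (CNP0319148.1)
Conditions: TsOH·H2O (0.2 equiv), MeOH, 40 °C
Reagents that add atoms: none
Why: Acid-catalysed acetal exchange releases the phenol and dimethoxymethane (methoxymethyl ether cleavage). In methanol, ester exchange only regenerates the methyl ester, and catalytic sulfonic acid at this temperature should not ionise the C2–O1 ether or protonate the alkenes.

## Compound list

1 | (R)-(−)-linalool, (3R)-3,7-dimethylocta-1,6-dien-3-ol | CC(C)=CCC[C@](O)(C)C=C | starting material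
2 | (2E,6R)-2,6-dimethylocta-2,7-diene-1,6-diol | OC/C(C)=C/CC[C@](O)(C)C=C | intermediate
3 | (3R,6E)-8-bromo-3,7-dimethylocta-1,6-dien-3-ol | BrC/C(C)=C/CC[C@](O)(C)C=C | intermediate
4 | (4E,8R)-8-hydroxy-4,8-dimethyldeca-4,9-dienenitrile | N#CCC/C(C)=C/CC[C@](O)(C)C=C | intermediate
5 | (4E,8R)-N-(diisobutylalumanyl)-8-[(diisobutylalumanyl)oxy]-4,8-dimethyldeca-4,9-dien-1-imine | CC(C)C[Al](CC(C)C)N=CCC/C(C)=C/CC[C@](O[Al](CC(C)C)CC(C)C)(C)C=C | intermediate (not isolated)
6 | (4E,8R)-8-hydroxy-4,8-dimethyldeca-4,9-dienal | O=CCC/C(C)=C/CC[C@](O)(C)C=C | intermediate
7 | methyl 2-[bis(2,2,2-trifluoroethoxy)phosphoryl]propanoate | COC(=O)C(C)P(=O)(OCC(F)(F)F)OCC(F)(F)F | starting material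
8 | methyl (2Z,6E,10R)-10-hydroxy-2,6,10-trimethyldodeca-2,6,11-trienoate | COC(=O)/C(C)=C\CC/C(C)=C/CC[C@](O)(C)C=C | intermediate
9 | 3-bromo-5-methylphenol | Cc1cc(O)cc(Br)c1 | starting material
10 | 3-bromo-4-iodo-5-methylphenol | Cc1cc(O)cc(Br)c1I | intermediate
11 | 1-bromo-2-iodo-5-(methoxymethoxy)-3-methylbenzene | COCOc1cc(C)c(I)c(Br)c1 | intermediate
12 | methyl (2Z,6E,10S)-12-(9-borabicyclo[3.3.1]nonan-9-yl)-10-hydroxy-2,6,10-trimethyldodeca-2,6-dienoate | COC(=O)/C(C)=C\CC/C(C)=C/CC[C@](O)(C)CCB1C2CCCC1CCC2 | intermediate (not isolated)
13 | methyl (2Z,6E,10R)-12-[2-bromo-4-(methoxymethoxy)-6-methylphenyl]-10-hydroxy-2,6,10-trimethyldodeca-2,6-dienoate | COC(=O)/C(C)=C\CC/C(C)=C/CC[C@](O)(C)CCc1c(C)cc(OCOC)cc1Br | intermediate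
14 | methyl (2Z,6E)-9-[(2R)-7-(methoxymethoxy)-2,5-dimethylchroman-2-yl]-2,6-dimethylnona-2,6-dienoate | COC(=O)/C(C)=C\CC/C(C)=C/CC[C@]1(C)CCc2c(C)cc(OCOC)cc2O1 | intermediate
15 | methyl (2Z,6E)-9-[(2R)-7-hydroxy-2,5-dimethylchroman-2-yl]-2,6-dimethylnona-2,6-dienoate | COC(=O)/C(C)=C\CC/C(C)=C/CC[C@]1(C)CCc2c(C)cc(O)cc2O1 | target

## Step count and least certain steps

Total step count: 10. Longest linear sequence: 8 steps from 1 (steps 1 to 5, 8, 9 and 10); the arene branch from 9 adds steps 6 and 7.

Step 9 (key step). The most likely failure is slow C–O reductive elimination at the crowded tertiary alkoxide, so that the arylpalladium bromide is diverted to loss of bromine or the catalyst decays. A second concern is slow erosion of the Z geometry if heating with carbonate has to be prolonged. The fallback replaces the palladium cycle by a copper-mediated Ullmann etherification, in which this reductive elimination is no longer the weak point. It sets out from 13. Halogen exchange with NaI, CuI and trans-N,N'-dimethylcyclohexane-1,2-diamine in dioxane at 110 °C should give methyl (2Z,6E,10R)-10-hydroxy-12-[2-iodo-4-(methoxymethoxy)-6-methylphenyl]-2,6,10-trimethyldodeca-2,6-dienoate F1. Monovalent copper (CuI with 3,4,7,8-tetramethyl-1,10-phenanthroline and Cs2CO3 in toluene at 110 °C) should then close O1–C8a, and the route is rejoined at 14.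

Step 8. The iodide of 11 lies between bromine and methyl, so transmetalation and coupling may be slow. Borane 12 could then be lost by protodeboronation or β-hydride elimination, and forcing the reaction may erode the preference for iodide over bromide. The fallback changes the carbon–carbon bond-forming event from transmetalation to carbopalladation. It sets out from 8 and 11. A ligand-free Heck arylation (Pd(OAc)2, Bu4NCl, NaHCO3, DMF, 70 °C), which activates only the iodide, should give methyl (2Z,6E,10R,11E)-12-[2-bromo-4-(methoxymethoxy)-6-methylphenyl]-10-hydroxy-2,6,10-trimethyldodeca-2,6,11-trienoate F2. No ketone can form because the carbinol carbon has no hydrogen. Hydrogenation with RhCl(PPh3)3 under H2 (1 atm) in toluene/EtOH should saturate the disubstituted styrenyl alkene in preference to the two trisubstituted alkenes without touching the C–Br bond, and the route is rejoined at 13.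

Step 3. The hydroxyl of 3 is deprotonated under the reaction conditions. The lithium alkoxide may close a five-membered cyclic ether by allylic displacement with transposition, and the product nitrile may be alkylated a second time. The fallback masks the hydroxyl. It sets out from 3. Et3SiOTf and 2,6-lutidine in CH2Cl2 at −78 °C should give triethyl{[(3R,6E)-8-bromo-3,7-dimethylocta-1,6-dien-3-yl]oxy}silane F3. Alkylation with lithioacetonitrile as in step 3 should give (4E,8R)-4,8-dimethyl-8-[(triethylsilyl)oxy]deca-4,9-dienenitrile F4. HF·pyridine in THF at 0 °C removes the silyl group, and the route is rejoined at 4.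

Step 6. The para position of 9 is flanked by bromine and methyl, so iodination may stray to the two positions ortho to the hydroxyl or go twice. The fallback uses para-selective nitrosation and a Sandmeyer-type iodination, which fix the position of the iodine through nitrogen. It sets out from 9. NaNO2 in aqueous HCl at 0 °C should give 3-bromo-5-methyl-4-nitrosophenol F5. Reduction with Na2S2O4 in aqueous ethanol should give 4-amino-3-bromo-5-methylphenol F6. Diazotisation (NaNO2, aqueous HCl, 0 °C) should give 2-bromo-4-hydroxy-6-methylbenzenediazonium chloride F7, which is not isolated and is treated with KI. The route is rejoined at 10.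

## Further compounds

F1 | step 9 | methyl (2Z,6E,10R)-10-hydroxy-12-[2-iodo-4-(methoxymethoxy)-6-methylphenyl]-2,6,10-trimethyldodeca-2,6-dienoate | COC(=O)/C(C)=C\CC/C(C)=C/CC[C@](O)(C)CCc1c(C)cc(OCOC)cc1I
F2 | step 8 | methyl (2Z,6E,10R,11E)-12-[2-bromo-4-(methoxymethoxy)-6-methylphenyl]-10-hydroxy-2,6,10-trimethyldodeca-2,6,11-trienoate | COC(=O)/C(C)=C\CC/C(C)=C/CC[C@](O)(C)/C=C/c1c(C)cc(OCOC)cc1Br
F3 | step 3 | triethyl{[(3R,6E)-8-bromo-3,7-dimethylocta-1,6-dien-3-yl]oxy}silane | BrC/C(C)=C/CC[C@](O[Si](CC)(CC)CC)(C)C=C
F4 | step 3 | (4E,8R)-4,8-dimethyl-8-[(triethylsilyl)oxy]deca-4,9-dienenitrile | N#CCC/C(C)=C/CC[C@](O[Si](CC)(CC)CC)(C)C=C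
F5 | step 6 | 3-bromo-5-methyl-4-nitrosophenol | Cc1cc(O)cc(Br)c1N=O
F6 | step 6 | 4-amino-3-bromo-5-methylphenol | Cc1cc(O)cc(Br)c1N
F7 | step 6 | 2-bromo-4-hydroxy-6-methylbenzenediazonium chloride | Cc1cc(O)cc(Br)c1[N+]#N.[Cl-]
A1 | alternative 1 | 2-ethenyl-5-(methoxymethoxy)-1-methyl-3-[(3-methylpenta-1,4-dien-3-yl)oxy]benzene | C=Cc1c(C)cc(OCOC)cc1OC(C)(C=C)C=C
A2 | alternative 1 | (R)-2-ethenyl-7-(methoxymethoxy)-2,5-dimethyl-2H-chromene | C=C[C@]1(C)C=Cc2c(C)cc(OCOC)cc2O1
A3 | alternative 1 | methyl (2Z,6E)-7-iodo-2,6-dimethylhepta-2,6-dienoate | COC(=O)/C(C)=C\CC/C(C)=C/I
A4 | alternative 2 | (S)-6-methyl-6-(4-methylpent-3-en-1-yl)oxan-2-one | CC(C)=CCC[C@]1(C)CCCC(=O)O1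
A5 | alternative 2 | pentane-2,4-dione | CC(=O)CC(C)=O
A6 | alternative 2 | (R)-2,5-dimethyl-2-(4-methylpent-3-en-1-yl)chroman-7-ol | CC(C)=CCC[C@]1(C)CCc2c(C)cc(O)cc2O1
A7 | alternative 3 | methyl [5-[2-hydroxy-4-(methoxymethoxy)-6-methylphenyl]-3-methylpent-1-en-3-yl] carbonate (racemic) | COC(=O)OC(C)(C=C)CCc1c(C)cc(OCOC)cc1O
A8 | alternative 3 | (S)-2-ethenyl-7-(methoxymethoxy)-2,5-dimethylchromane | C=C[C@]1(C)CCc2c(C)cc(OCOC)cc2O1
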